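**Retrosynthetic overview**

1. The target comes from a protected biflavanone (two benzyl ethers on unit 1, a 5''-methyl ether on unit 2) by one BCl3 operation that cleaves the benzyl ethers and only the carbonyl-chelated 5''-O-methyl group.
2. Key disconnection: the chromanone of unit 2 is opened at C4''–C4a'' (acyl–aryl) and O1''–C8a'', giving a syn-aldol N-acyl oxazolidinone and 3,5-dimethoxybenzyne. The enabling feature is the 1,3-relationship of the C2'' hydroxyl oxygen and the C4'' imide carbonyl: O-arylation puts the aryl carbanion (future C4a'') in position to close the six-membered ring O1''–C2''–C3''–C4''–C4a''–C8a'', and the methoxy group next to the aryne fixes the 5'',7''-oxygen pattern.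
3. C2''/C3'' (cis in the ring) come from an Evans syn-aldol of the unit 1 flavanone-3-acetyl imide with 4-methoxybenzaldehyde; the same (S)-auxiliary is the leaving group of the key step.
4. Unit 1 is built by the same aldol/aryne logic from a succinate half-ester imide, 4-methoxybenzaldehyde and 3,5-bis(benzyloxy)benzyne, followed by base epimerisation at C3 to the trans (2S,3R) flavanone.
5. Ring order: benzo ring and pyranone ring of unit 1 together (step 5), then benzo ring and pyranone ring of unit 2 together (step 11); the two 4-methoxyphenyl rings arrive with the aldehyde.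

Key step: step 11

Remark on the chemistry: flavanone locants are used; unprimed locants belong to the 5,7-dihydroxy flavanone (unit 1, trans, 2S,3R), doubly primed locants to the 5-hydroxy-7-methoxy flavanone (unit 2, cis, 2''S,3''S). A syn-aldol maps onto a cis-2,3-disubstituted chromanone, so both aldol reactions use the (S)-auxiliary and unit 1 is corrected to trans by epimerisation at C3.

**Route**

Step 1
Reactants: 1 3,5-bis(benzyloxy)phenol
Product: 2 3,5-bis(benzyloxy)-2-bromophenol
Conditions: NBS (1.0 equiv), CH2Cl2, −78 → 0 °C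
Reagents that add atoms: N-bromosuccinimide, O=C1CCC(=O)N1Br
Why: Electrophilic aromatic bromination directed ortho to the free hydroxyl in a non-polar solvent at low temperature (the para position is flanked by two benzyloxy groups), any 4-bromo isomer being removed by chromatography.

Step 2
Reactants: 2 3,5-bis(benzyloxy)-2-bromophenol
Product: 5 3,5-bis(benzyloxy)-2-(trimethylsilyl)phenyl trifluoromethanesulfonate, via (2-bromoaryloxy)trimethylsilane 3 (not isolated), via lithium 2-(trimethylsilyl)phenoxide 4 (not isolated)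
Conditions: HMDS, THF, 70 °C, then evaporate; n-BuLi, THF, −100 °C; Tf2O, −100 → 23 °C
Reagents that add atoms: hexamethyldisilazane, C[Si](C)(C)N[Si](C)(C)C; trifluoromethanesulfonic anhydride, O=S(=O)(OS(=O)(=O)C(F)(F)F)C(F)(F)F
Why: O-silylation, bromine–lithium exchange and retro-Brook (1,3 O-to-C) silyl migration give the ortho-silyl phenoxide, which is O-triflated; this is the standard entry to ortho-silylaryl triflates, and the exchange at −100 °C is faster than benzylic deprotonation.

Step 3
Reactants: 6 4-tert-butoxy-4-oxobutanoic acid; 7 (S)-4-benzyloxazolidin-2-one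
Product: 8 tert-butyl 4-[(4S)-4-benzyl-2-oxooxazolidin-3-yl]-4-oxobutanoate
Conditions: DCC, DMAP (0.2 equiv), CH2Cl2, 0 → 23 °C
Reagents that add atoms: none
Why: Carbodiimide-mediated (Steglich-type) N-acylation of the oxazolidinone by the free acid, to which the tert-butyl ester is inert.

Step 4
Reactants: 8 tert-butyl 4-[(4S)-4-benzyl-2-oxooxazolidin-3-yl]-4-oxobutanoate; 9 4-methoxybenzaldehyde
Product: 11 tert-butyl (3S,4S)-3-[(4S)-4-benzyl-2-oxooxazolidine-3-carbonyl]-4-hydroxy-4-(4-methoxyphenyl)butanoate, via dibutylboron Z-enolate 10 (not isolated)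
Conditions: n-Bu2BOTf, iPr2NEt, CH2Cl2, −78 → 0 °C; 9, −78 → 0 °C; pH 7 buffer, MeOH, 30% H2O2, 0 °C
Reagents that add atoms: none
Why: Evans syn-aldol reaction in which the imide (not the tert-butyl ester) forms the Z-boron enolate and the closed chair (Zimmerman–Traxler) transition state, shielded on one face by the benzyl group of the (S)-auxiliary, sets the carbinol carbon (future C2, S) and the alpha carbon syn to it; the bulky ester keeps the hydroxyl from lactonising.

Step 5
Reactants: 11 tert-butyl (3S,4S)-3-[(4S)-4-benzyl-2-oxooxazolidine-3-carbonyl]-4-hydroxy-4-(4-methoxyphenyl)butanoate; 5 3,5-bis(benzyloxy)-2-(trimethylsilyl)phenyl trifluoromethanesulfonate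
Product: 13 tert-butyl 2-[(2S,3R)-5,7-bis(benzyloxy)-2-(4-methoxyphenyl)-4-oxochroman-3-yl]acetate, via cis-flavanone ester 12 (not isolated)
Conditions: CsF (3 equiv), MeCN–toluene (1:3), 23 °C; then DBU (0.2 equiv), 23 °C
Reagents that add atoms: none
Why: Proposed new method: fluoride releases 3,5-bis(benzyloxy)benzyne from 5, the hydrogen-bonded alkoxide of 11 adds to the aryne carbon remote from the flanking benzyloxy group, and the ortho aryl carbanion closes the pyranone ring by 6-exo-trig attack on the exocyclic imide carbonyl with loss of the oxazolidinone, the closest known reaction types being the fluoride-mediated aryne/methyl salicylate annulation to xanthones and the aryne ring expansion of N-H beta-lactams to 2,3-dihydroquinolin-4-ones; C2 (S) is carried over with retention because the C–O bond is never broken, and DBU then epimerises C3 through the enol to the thermodynamically preferred trans (diequatorial) flavanone.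

Step 6
Reactants: 13 tert-butyl 2-[(2S,3R)-5,7-bis(benzyloxy)-2-(4-methoxyphenyl)-4-oxochroman-3-yl]acetate
Product: 14 2-[(2S,3R)-5,7-bis(benzyloxy)-2-(4-methoxyphenyl)-4-oxochroman-3-yl]acetic acid
Conditions: TFA–CH2Cl2 (1:4), 0 → 23 °C
Reagents that add atoms: none
Why: Acidolysis of the tert-butyl ester (E1 loss of 2-methylpropene), which aryl benzyl ethers, aryl methyl ethers and the chromanone should survive in cold TFA.

Step 7
Reactants: 14 2-[(2S,3R)-5,7-bis(benzyloxy)-2-(4-methoxyphenyl)-4-oxochroman-3-yl]acetic acid; 7 (S)-4-benzyloxazolidin-2-one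
Product: 15 (4S)-4-benzyl-3-{2-[(2S,3R)-5,7-bis(benzyloxy)-2-(4-methoxyphenyl)-4-oxochroman-3-yl]acetyl}oxazolidin-2-one
Conditions: DCC, DMAP (0.2 equiv), CH2Cl2, 0 → 23 °C
Reagents that add atoms: none
Why: Carbodiimide-mediated (Steglich-type) N-acylation without strong base, so the trans-flavanone stereocentres are not disturbed.

Step 8
Reactants: 15 (4S)-4-benzyl-3-{2-[(2S,3R)-5,7-bis(benzyloxy)-2-(4-methoxyphenyl)-4-oxochroman-3-yl]acetyl}oxazolidin-2-one; 9 4-methoxybenzaldehyde
Product: 17 (4S)-4-benzyl-3-[(2S,3S)-2-[(2S,3R)-5,7-bis(benzyloxy)-2-(4-methoxyphenyl)-4-oxochroman-3-yl]-3-hydroxy-3-(4-methoxyphenyl)propanoyl]oxazolidin-2-one, via dibutylboron Z-enolate 16 (not isolated)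
Conditions: n-Bu2BOTf (1.3 equiv), iPr2NEt, CH2Cl2, −78 → 0 °C; 9, −78 → 0 °C; pH 7 buffer, MeOH, 30% H2O2, 0 °C
Reagents that add atoms: none
Why: Evans syn-aldol reaction under reagent control (Z-boron enolate, closed chair transition state, attack on the face opposite the auxiliary benzyl group) sets C3'' (S) and C2'' (S) syn; the imide methylene should be enolised in preference to the chromanone, whose carbonyl is a hindered vinylogous ester with only one tertiary alpha hydrogen.

Step 9
Reactants: 18 3,5-dimethoxyphenol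
Product: 19 2-bromo-3,5-dimethoxyphenol
Conditions: NBS (1.0 equiv), CH2Cl2, −78 → 0 °C
Reagents that add atoms: N-bromosuccinimide, O=C1CCC(=O)N1Br
Why: Electrophilic aromatic bromination ortho to the free hydroxyl, as in step 1, any 4-bromo isomer being removed by chromatography.

Step 10
Reactants: 19 2-bromo-3,5-dimethoxyphenol
Product: 22 3,5-dimethoxy-2-(trimethylsilyl)phenyl trifluoromethanesulfonate, via (2-bromoaryloxy)trimethylsilane 20 (not isolated), via lithium 2-(trimethylsilyl)phenoxide 21 (not isolated)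
Conditions: HMDS, THF, 70 °C, then evaporate; n-BuLi, THF, −100 °C; Tf2O, −100 → 23 °C
Reagents that add atoms: hexamethyldisilazane, C[Si](C)(C)N[Si](C)(C)C; trifluoromethanesulfonic anhydride, O=S(=O)(OS(=O)(=O)C(F)(F)F)C(F)(F)F
Why: O-silylation, bromine–lithium exchange, retro-Brook silyl migration and O-triflation, as in step 2.

Step 11
Reactants: 17 (4S)-4-benzyl-3-[(2S,3S)-2-[(2S,3R)-5,7-bis(benzyloxy)-2-(4-methoxyphenyl)-4-oxochroman-3-yl]-3-hydroxy-3-(4-methoxyphenyl)propanoyl]oxazolidin-2-one; 22 3,5-dimethoxy-2-(trimethylsilyl)phenyl trifluoromethanesulfonate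
Product: 23 (2S,3R)-5,7-bis(benzyloxy)-3-[(2S,3S)-5,7-dimethoxy-2-(4-methoxyphenyl)-4-oxochroman-3-yl]-2-(4-methoxyphenyl)chroman-4-one
Conditions: CsF (2.5 equiv), MeCN–toluene (1:3), 0 → 23 °C; pH 7 buffer quench
Reagents that add atoms: none
Why: Proposed new method: fluoride-induced 1,2-elimination of 22 gives 3,5-dimethoxybenzyne, the hydrogen-bonded C2'' alkoxide of 17 adds to the aryne carbon remote from the flanking methoxy group, and the resulting ortho aryl carbanion (future C4a'') attacks the exocyclic imide carbonyl C4'' and expels the oxazolidinone anion, which takes up the proton lost from the hydroxyl. The closest known reaction types are the fluoride-mediated annulation of arynes with methyl salicylates to xanthones (O-arylation followed by intramolecular acyl substitution) and the aryne ring expansion of N-H beta-lactams to 2,3-dihydroquinolin-4-ones; new here are an aliphatic aldolate as the nucleophile and an N-acyl oxazolidinone as the internal acyl donor. The pyranone ring of unit 2 is closed in the 6-exo-trig mode by the C4''–C4a'' bond directly after the intermolecular O1''–C8a'' bond, so the benzo ring and the heterocycle of unit 2 are both added in this one operation. No stereocentre is created: C2'' and C3'' come from step 8 and stay cis because neither the C2''–O bond nor the C3''–H bond is broken, and the auxiliary leaves as a weakly basic amide that ends up neutral. The step needs regioselectivity in the aryne addition (secured by the inductive effect of the 3-methoxy group, which places the carbanion next to it and gives the 5'',7''-pattern), chemoselectivity for the imide over the unit 1 ketone (six- against seven-membered transition state), and no epimerisation at C3'' (sparingly soluble CsF in a mostly non-polar medium, low temperature, buffered quench).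

Step 12
Reactants: 23 (2S,3R)-5,7-bis(benzyloxy)-3-[(2S,3S)-5,7-dimethoxy-2-(4-methoxyphenyl)-4-oxochroman-3-yl]-2-(4-methoxyphenyl)chroman-4-one
Product: 24 (2S,3R)-5,7-dihydroxy-3-[(2S,3S)-5-hydroxy-7-methoxy-2-(4-methoxyphenyl)-4-oxochroman-3-yl]-2-(4-methoxyphenyl)chroman-4-one (CNP0184936.3)
Conditions: BCl3 (10 equiv), C6HMe5 (6 equiv), CH2Cl2, −78 °C, then 0 °C; H2O quench
Reagents that add atoms: none
Why: Lewis-acid ether cleavage in which BCl3 removes both benzyl ethers at −78 °C (the benzyl cation is trapped by pentamethylbenzene in a Friedel–Crafts alkylation) and on warming cleaves only the 5''-methyl ether, which is activated through a six-membered boron chelate with the C4'' carbonyl, while the 7''- and the two 4'-methyl ethers lack this activation.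

**Compound list**

1 | 3,5-bis(benzyloxy)phenol | Oc1cc(OCc2ccccc2)cc(OCc2ccccc2)c1 | starting material
2 | 3,5-bis(benzyloxy)-2-bromophenol | Oc1cc(OCc2ccccc2)cc(OCc2ccccc2)c1Br | intermediate
3 | [3,5-bis(benzyloxy)-2-bromophenoxy]trimethylsilane | C[Si](C)(C)Oc1cc(OCc2ccccc2)cc(OCc2ccccc2)c1Br | intermediate
4 | lithium 3,5-bis(benzyloxy)-2-(trimethylsilyl)phenoxide | [Li+].[O-]c1cc(OCc2ccccc2)cc(OCc2ccccc2)c1[Si](C)(C)C | intermediate
5 | 3,5-bis(benzyloxy)-2-(trimethylsilyl)phenyl trifluoromethanesulfonate | C[Si](C)(C)c1c(OCc2ccccc2)cc(OCc2ccccc2)cc1OS(=O)(=O)C(F)(F)F | intermediate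
6 | 4-tert-butoxy-4-oxobutanoic acid | CC(C)(C)OC(=O)CCC(=O)O | starting material
7 | (S)-4-benzyloxazolidin-2-one | O=C1N[C@@H](Cc2ccccc2)CO1 | starting material
8 | tert-butyl 4-[(4S)-4-benzyl-2-oxooxazolidin-3-yl]-4-oxobutanoate | CC(C)(C)OC(=O)CCC(=O)N1[C@@H](Cc2ccccc2)COC1=O | intermediate
9 | 4-methoxybenzaldehyde | COc1ccc(C=O)cc1 | starting material
10 | dibutylboron Z-enolate of 8 | CC(C)(C)OC(=O)C/C=C(\OB(CCCC)CCCC)N1[C@@H](Cc2ccccc2)COC1=O | intermediate
11 | tert-butyl (3S,4S)-3-[(4S)-4-benzyl-2-oxooxazolidine-3-carbonyl]-4-hydroxy-4-(4-methoxyphenyl)butanoate | O=C(N1[C@@H](Cc2ccccc2)COC1=O)[C@@H](CC(=O)OC(C)(C)C)[C@H](O)c1ccc(OC)cc1 | intermediate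
12 | tert-butyl 2-[(2S,3S)-5,7-bis(benzyloxy)-2-(4-methoxyphenyl)-4-oxochroman-3-yl]acetate (cis) | COc1ccc([C@H]2Oc3cc(OCc4ccccc4)cc(OCc4ccccc4)c3C(=O)[C@H]2CC(=O)OC(C)(C)C)cc1 | intermediate
13 | tert-butyl 2-[(2S,3R)-5,7-bis(benzyloxy)-2-(4-methoxyphenyl)-4-oxochroman-3-yl]acetate (trans) | COc1ccc([C@H]2Oc3cc(OCc4ccccc4)cc(OCc4ccccc4)c3C(=O)[C@@H]2CC(=O)OC(C)(C)C)cc1 | intermediate
14 | 2-[(2S,3R)-5,7-bis(benzyloxy)-2-(4-methoxyphenyl)-4-oxochroman-3-yl]acetic acid | COc1ccc([C@H]2Oc3cc(OCc4ccccc4)cc(OCc4ccccc4)c3C(=O)[C@@H]2CC(=O)O)cc1 | intermediate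
15 | (4S)-4-benzyl-3-{2-[(2S,3R)-5,7-bis(benzyloxy)-2-(4-methoxyphenyl)-4-oxochroman-3-yl]acetyl}oxazolidin-2-one | COc1ccc([C@H]2Oc3cc(OCc4ccccc4)cc(OCc4ccccc4)c3C(=O)[C@@H]2CC(=O)N5[C@@H](Cc6ccccc6)COC5=O)cc1 | intermediate
16 | dibutylboron Z-enolate of 15 | COc1ccc([C@H]2Oc3cc(OCc4ccccc4)cc(OCc4ccccc4)c3C(=O)[C@@H]2/C=C(\OB(CCCC)CCCC)N5[C@@H](Cc6ccccc6)COC5=O)cc1 | intermediate
17 | (4S)-4-benzyl-3-[(2S,3S)-2-[(2S,3R)-5,7-bis(benzyloxy)-2-(4-methoxyphenyl)-4-oxochroman-3-yl]-3-hydroxy-3-(4-methoxyphenyl)propanoyl]oxazolidin-2-one | COc1ccc([C@H]2Oc3cc(OCc4ccccc4)cc(OCc4ccccc4)c3C(=O)[C@@H]2[C@H](C(=O)N5[C@@H](Cc6ccccc6)COC5=O)[C@H](O)c7ccc(OC)cc7)cc1 | intermediate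
18 | 3,5-dimethoxyphenol | COc1cc(O)cc(OC)c1 | starting material
19 | 2-bromo-3,5-dimethoxyphenol | COc1cc(O)c(Br)c(OC)c1 | intermediate
20 | (2-bromo-3,5-dimethoxyphenoxy)trimethylsilane | COc1cc(O[Si](C)(C)C)c(Br)c(OC)c1 | intermediate
21 | lithium 3,5-dimethoxy-2-(trimethylsilyl)phenoxide | [Li+].[O-]c1cc(OC)cc(OC)c1[Si](C)(C)C | intermediate
22 | 3,5-dimethoxy-2-(trimethylsilyl)phenyl trifluoromethanesulfonate | COc1cc(OC)c([Si](C)(C)C)c(OS(=O)(=O)C(F)(F)F)c1 | intermediate
23 | (2S,3R)-5,7-bis(benzyloxy)-3-[(2S,3S)-5,7-dimethoxy-2-(4-methoxyphenyl)-4-oxochroman-3-yl]-2-(4-methoxyphenyl)chroman-4-one | COc1ccc([C@H]2Oc3cc(OCc4ccccc4)cc(OCc4ccccc4)c3C(=O)[C@@H]2[C@@H]2C(=O)c3c(OC)cc(OC)cc3O[C@@H]2c2ccc(OC)cc2)cc1 | intermediate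
24 | (2S,3R)-5,7-dihydroxy-3-[(2S,3S)-5-hydroxy-7-methoxy-2-(4-methoxyphenyl)-4-oxochroman-3-yl]-2-(4-methoxyphenyl)chroman-4-one | COc1ccc([C@H]2Oc3cc(O)cc(O)c3C(=O)[C@@H]2[C@@H]2C(=O)c3c(O)cc(OC)cc3O[C@@H]2c2ccc(OC)cc2)cc1 | target

**Step count and risks**

Total step count: 12. Longest linear sequence: 8 steps (steps 3, 4, 5, 6, 7, 8, 11, 12 from 6, or steps 1, 2, 5, 6, 7, 8, 11, 12 from 1).

Steps most likely to fail:

Step 11 (Proposed new method). The aryl carbanion may be protonated before it reaches the imide carbonyl, the aldolate may fragment by retro-aldol or acyl migration onto the carbamate, or C3'' may epimerise under the basic fluoride after ring closure. Fallback with known chemistry, setting out from 17: the aryne from 22 is used only as an O-arylating agent (CsF, MeCN, 23 °C; known aryne O-arylation of alcohols, the carbanion being protonated in the proton-donating solvent) to give the aryl ether imide F3. The auxiliary is cleaved with LiOH/H2O2 (THF–H2O, 0 °C) to the acid F4. Friedel–Crafts ring closure of this 3-aryloxypropanoic acid with (CF3CO)2O in CH2Cl2 at 0 °C (the two ortho positions of the 3,5-dimethoxyphenoxy ring are equivalent) comes back to the route at 23.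

Step 5 (Proposed new method). The same competition between protonation and acylation of the carbanion applies, and the alkoxide may be consumed by lactonisation onto the ester or by attack on the carbamate before it meets the aryne. Fallback with known chemistry, setting out from 11 and 5: aryne O-arylation in MeCN (CsF, 23 °C) gives the aryl ether imide F1. LiOH/H2O2 (THF–H2O, 0 °C) gives the acid F2. Friedel–Crafts acylation with (CF3CO)2O in CH2Cl2 at 0 °C with short contact closes the ring and comes back to the route at 12, which is epimerised with DBU to 13 as in step 5.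

Step 12. Further methyl ethers may be cleaved during the time needed for all three cleavages, unscavenged benzyl cations may C-benzylate the electron-rich rings, and the Lewis acid may promote epimerisation at C3''. Fallback, setting out from 23: the benzyl ethers are removed first under neutral hydrogenolysis (H2, Pd/C, EtOAc, 23 °C) to give the bis-phenol F5. A short, cold, chelation-controlled demethylation (BCl3, 3 equiv, CH2Cl2, −78 → −20 °C) then cleaves only the 5''-methyl ether and comes back to the route at 24.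

**Further compounds**

F1 | step 5 | tert-butyl (3S,4S)-3-[(4S)-4-benzyl-2-oxooxazolidine-3-carbonyl]-4-[3,5-bis(benzyloxy)phenoxy]-4-(4-methoxyphenyl)butanoate | O=C(N1[C@@H](Cc2ccccc2)COC1=O)[C@@H](CC(=O)OC(C)(C)C)[C@H](Oc1cc(OCc2ccccc2)cc(OCc2ccccc2)c1)c1ccc(OC)cc1
F2 | step 5 | (2S,3S)-3-[3,5-bis(benzyloxy)phenoxy]-2-(2-tert-butoxy-2-oxoethyl)-3-(4-methoxyphenyl)propanoic acid | OC(=O)[C@@H](CC(=O)OC(C)(C)C)[C@H](Oc1cc(OCc2ccccc2)cc(OCc2ccccc2)c1)c1ccc(OC)cc1
F3 | step 11 | (4S)-4-benzyl-3-[(2S,3S)-2-[(2S,3R)-5,7-bis(benzyloxy)-2-(4-methoxyphenyl)-4-oxochroman-3-yl]-3-(3,5-dimethoxyphenoxy)-3-(4-methoxyphenyl)propanoyl]oxazolidin-2-one | COc1ccc([C@H]2Oc3cc(OCc4ccccc4)cc(OCc4ccccc4)c3C(=O)[C@@H]2[C@H](C(=O)N5[C@@H](Cc6ccccc6)COC5=O)[C@H](Oc7cc(OC)cc(OC)c7)c8ccc(OC)cc8)cc1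
F4 | step 11 | (2S,3S)-2-[(2S,3R)-5,7-bis(benzyloxy)-2-(4-methoxyphenyl)-4-oxochroman-3-yl]-3-(3,5-dimethoxyphenoxy)-3-(4-methoxyphenyl)propanoic acid | COc1ccc([C@H]2Oc3cc(OCc4ccccc4)cc(OCc4ccccc4)c3C(=O)[C@@H]2[C@H](C(=O)O)[C@H](Oc5cc(OC)cc(OC)c5)c6ccc(OC)cc6)cc1
F5 | step 12 | (2S,3R)-5,7-dihydroxy-3-[(2S,3S)-5,7-dimethoxy-2-(4-methoxyphenyl)-4-oxochroman-3-yl]-2-(4-methoxyphenyl)chroman-4-one | COc1ccc([C@H]2Oc3cc(O)cc(O)c3C(=O)[C@@H]2[C@@H]2C(=O)c3c(OC)cc(OC)cc3O[C@@H]2c2ccc(OC)cc2)cc1
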